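**Retrosynthetic overview**

- The target comes from its 8-O-methyl ether by chelation-controlled demethylation next to the ketone.
- Key disconnection: both the cyclohexanone ring and the phenolic ring of the naphthalene are closed in one operation by a twofold Friedel–Crafts acylation of a chroman diacid. The chroman O–C2 bond then leaves as a β-aryloxy group, which aromatises the new naphthalene ring and frees the 5-OH.
- The chroman diacid comes from a 2-methoxychroman by acetal C-alkylation with an acetate enolate equivalent.
- The 2-methoxychroman comes from an enantioselective inverse-demand oxa-Diels–Alder reaction of an o-quinone methide with an aryl enol ether; this sets the only stereocentre that survives (C4).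
- Ring order: temporary chroman ring first, then cyclohexanone ring and naphthalene B ring together, then the chroman is opened. Building blocks: 1,4-dimethoxybenzene, succinic anhydride, 2-methoxybenzaldehyde.

The facial sense of the catalyst in step 4 must be confirmed; the catalyst enantiomer that gives the (4S)-chroman is used.

**Step 1**
Reactants: 1 1,4-dimethoxybenzene; 2 succinic anhydride
Product: 3 4-(2-hydroxy-5-methoxyphenyl)-4-oxobutanoic acid
Conditions: AlCl3 (3.2 equiv), ClCH2CH2Cl, 0 → 70 °C; aqueous work-up
Reagents that add atoms: none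
Why: Friedel–Crafts acylation of the symmetrical electron-rich arene gives a single regioisomer, and the excess AlCl3 chelated between the new ketone and the ortho-methoxy group cleaves only that methyl ether, leaving the para-methoxy group in place.

**Step 2**
Reactants: 3 4-(2-hydroxy-5-methoxyphenyl)-4-oxobutanoic acid
Product: 4 rac-5-(2-hydroxy-5-methoxyphenyl)oxolan-2-one
Conditions: NaBH4, 1 M NaOH, 0 °C → rt; then HCl to pH 2, 0 °C → rt
Reagents that add atoms: none
Why: Borohydride reduction of the aryl ketone gives the γ-hydroxy acid, which lactonises on acidification, and the new stereocentre is deliberately left racemic because it is erased when the o-quinone methide forms in step 4.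

**Step 3**
Reactants: 5 2-methoxybenzaldehyde; 6 (methoxymethyl)triphenylphosphonium chloride
Product: 7 1-methoxy-2-(2-methoxyethenyl)benzene (E/Z mixture, E isomer drawn)
Conditions: KOtBu, THF, 0 °C → rt
Reagents that add atoms: none
Why: Wittig olefination with the non-stabilised methoxymethylene ylide gives the enol ether as an E/Z mixture, which is acceptable because both stereocentres that arise from this double bond are destroyed in step 6.

**Step 4**
Reactants: 4 rac-5-(2-hydroxy-5-methoxyphenyl)oxolan-2-one; 7 1-methoxy-2-(2-methoxyethenyl)benzene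
Product: 8 3-[(2S,3R,4S)-2,6-dimethoxy-3-(2-methoxyphenyl)-3,4-dihydro-2H-1-benzopyran-4-yl]propanoic acid (major all-trans isomer drawn; C2/C3 epimers carried along, all 4S)
Conditions: 3,3′-bis(2,4,6-triisopropylphenyl)-BINOL N-triflylphosphoramide (5 mol%, enantiomer chosen for the required C4 configuration), 4 Å MS, PhMe, −20 °C → rt, slow addition of 7 (1.5 equiv)
Reagents that add atoms: none
Why: Proposed new method: the chiral Brønsted acid ionises the benzylic lactone C–O bond with help from the ortho-phenol to give a hydrogen-bonded o-quinone methide (no water is released, so the enol ether is not hydrolysed), the enol ether then adds in an inverse-electron-demand oxa-Diels–Alder reaction with its aryl-bearing carbon bonding to the methide carbon and its oxocarbenium carbon to oxygen, and the catalyst pocket shields one face of the achiral methide so that C4 is formed S from either enantiomer of 4 (enantioconvergent); the closest known reaction types are chiral phosphoric acid-catalysed [4+2] cycloadditions of in situ o-quinone methides with enamides or styrenes and the thermal o-quinone methide/vinyl ether cycloaddition.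

**Step 5**
Reactants: 8 3-[(2S,3R,4S)-2,6-dimethoxy-3-(2-methoxyphenyl)-3,4-dihydro-2H-1-benzopyran-4-yl]propanoic acid; 9 tert-butyl[(1-methoxyethenyl)oxy]dimethylsilane
Product: 11 3-[(2R,3R,4S)-2-(carboxymethyl)-6-methoxy-3-(2-methoxyphenyl)-3,4-dihydro-2H-1-benzopyran-4-yl]propanoic acid, via 3-[(2R,3R,4S)-6-methoxy-2-(2-methoxy-2-oxoethyl)-3-(2-methoxyphenyl)-3,4-dihydro-2H-1-benzopyran-4-yl]propanoic acid 10 (not isolated)
Conditions: 9 (2.5 equiv), TMSOTf (10 mol%), CH2Cl2, −78 → −40 °C; then LiOH, THF/H2O, rt; HCl work-up
Reagents that add atoms: lithium hydroxide, [Li+].[OH-]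
Why: Lewis acid ionisation of the cyclic O,O-acetal gives a chromanyl oxocarbenium ion that is trapped by the silyl ketene acetal (Mukaiyama-type acetal alkylation, mainly trans to the C3 aryl group, the C2 configuration being irrelevant), and saponification of the methyl ester then gives the diacid with C4 untouched.

**Step 6**
Reactants: 11 3-[(2R,3R,4S)-2-(carboxymethyl)-6-methoxy-3-(2-methoxyphenyl)-3,4-dihydro-2H-1-benzopyran-4-yl]propanoic acid
Product: 13 (4S)-5-hydroxy-4-(4-hydroxy-8-methoxynaphthalen-1-yl)-8-methoxy-3,4-dihydronaphthalen-1(2H)-one, via pentacyclic diketone (chroman of 11 with the propanoic arm closed onto C5 and the acetic arm closed onto the 2-methoxyphenyl ring, configuration as in 11) 12 (not isolated)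
Conditions: Eaton's reagent (P2O5, MeSO3H), 45 °C; ice-water quench; then Et3N, MeOH, rt
Reagents that add atoms: none
Why: Twofold intramolecular Friedel–Crafts acylation closes both six-membered ketone rings in one pot, because the propanoic arm can only reach C5 of the chroman (ortho to OMe) and the acetic arm can only reach the free ortho position of the 2-methoxyphenyl group (closure onto C8 of the chroman would need a bridged anti-Bredt-type ring), after which base triggers E1cB loss of the β-aryloxy group (retro-oxa-Michael) and the resulting 4H-naphthalen-1-one tautomerises to the naphthol, erasing C2 and C3 while C4, never next to a cation or an enolisable position, keeps its S configuration.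

**Step 7**
Reactants: 13 (4S)-5-hydroxy-4-(4-hydroxy-8-methoxynaphthalen-1-yl)-8-methoxy-3,4-dihydronaphthalen-1(2H)-one
Product: 14 (4S)-5,8-dihydroxy-4-(4-hydroxy-8-methoxynaphthalen-1-yl)-3,4-dihydronaphthalen-1(2H)-one
Conditions: BCl3 (5 equiv), CH2Cl2, −78 → 0 °C; aqueous NaHCO3
Reagents that add atoms: none
Why: Chelation-controlled demethylation, in which BCl3 bound between the C1 carbonyl and the peri 8-methoxy group cleaves only that ether while the unchelated naphthyl methyl ether survives at low temperature.

**Compound list**

1 | 1,4-dimethoxybenzene | COc1ccc(OC)cc1 | starting material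
2 | succinic anhydride | O=C1CCC(=O)O1 | starting material
3 | 4-(2-hydroxy-5-methoxyphenyl)-4-oxobutanoic acid | COc1ccc(O)c(C(=O)CCC(=O)O)c1 | intermediate
4 | rac-5-(2-hydroxy-5-methoxyphenyl)oxolan-2-one | COc1ccc(O)c(C2CCC(=O)O2)c1 | intermediate
5 | 2-methoxybenzaldehyde | COc1ccccc1C=O | starting material
6 | (methoxymethyl)triphenylphosphonium chloride | COC[P+](c1ccccc1)(c1ccccc1)c1ccccc1.[Cl-] | starting material
7 | 1-methoxy-2-(2-methoxyethenyl)benzene (E/Z mixture, E drawn) | CO/C=C/c1ccccc1OC | intermediate
8 | 3-[(2S,3R,4S)-2,6-dimethoxy-3-(2-methoxyphenyl)-3,4-dihydro-2H-1-benzopyran-4-yl]propanoic acid | COc1ccc2c(c1)[C@@H](CCC(=O)O)[C@H](c1ccccc1OC)[C@@H](OC)O2 | intermediate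
9 | tert-butyl[(1-methoxyethenyl)oxy]dimethylsilane | C=C(OC)O[Si](C)(C)C(C)(C)C | starting material
10 | 3-[(2R,3R,4S)-6-methoxy-2-(2-methoxy-2-oxoethyl)-3-(2-methoxyphenyl)-3,4-dihydro-2H-1-benzopyran-4-yl]propanoic acid | COc1ccc2c(c1)[C@@H](CCC(=O)O)[C@H](c1ccccc1OC)[C@@H](CC(=O)OC)O2 | intermediate
11 | 3-[(2R,3R,4S)-2-(carboxymethyl)-6-methoxy-3-(2-methoxyphenyl)-3,4-dihydro-2H-1-benzopyran-4-yl]propanoic acid | COc1ccc2c(c1)[C@@H](CCC(=O)O)[C@H](c1ccccc1OC)[C@@H](CC(=O)O)O2 | intermediate
12 | pentacyclic diketone (chroman with peri-fused cyclohexanone and 2,3-fused 8-methoxy-1-tetralone ring; configuration as in 11) | COc1ccc2O[C@@H]4CC(=O)c5cccc(OC)c5[C@H]4[C@@H]3CCC(=O)c1c23 | intermediate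
13 | (4S)-5-hydroxy-4-(4-hydroxy-8-methoxynaphthalen-1-yl)-8-methoxy-3,4-dihydronaphthalen-1(2H)-one | COc1cccc2c(O)ccc([C@@H]3CCC(=O)c4c(OC)ccc(O)c43)c12 | intermediate
14 | (4S)-5,8-dihydroxy-4-(4-hydroxy-8-methoxynaphthalen-1-yl)-3,4-dihydronaphthalen-1(2H)-one | COc1cccc2c(O)ccc([C@@H]3CCC(=O)c4c(O)ccc(O)c43)c12 | target

**Step count and risks**

Total step count: 7. Longest linear sequence: 6 (steps 1, 2, 4, 5, 6, 7).

Steps most likely to fail:

Step 4 is the most uncertain. An alkyl-substituted o-quinone methide may tautomerise to the vinylphenol or react with the enol ether with low enantioselectivity. The fallback sets out from 7 and 4 and comes back at 8, and it activates the nucleophile covalently instead of the electrophile by acid. Enol ether 7 is hydrolysed (aqueous HCl, THF) to (2-methoxyphenyl)acetaldehyde F1. F1 and 4 are then combined under enamine catalysis ((R)-α,α-diphenylprolinol trimethylsilyl ether 20 mol%, NaOAc, CHCl3). The catalyst-bound enamine adds to the o-quinone methide that 4 releases under weak base, and the adduct closes to the lactol 3-[(3R,4S)-2-hydroxy-6-methoxy-3-(2-methoxyphenyl)-3,4-dihydro-2H-1-benzopyran-4-yl]propanoic acid F2. Methanol with PPTS converts F2 into acetal 8.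

Step 6 is the next risk. Closure onto the unactivated 2-methoxyphenyl ring may be slow, the β-aryloxy acid may eliminate before it cyclises, and the naphthol product may suffer acid-induced retro-Friedel–Crafts loss of the C4 configuration. The fallback sets out from 11 and comes back at 13, and it closes the naphthalene ring by a pericyclic step instead of electrophilic substitution. Trifluoroacetic anhydride at room temperature closes only the electron-rich ring to give the tetracyclic keto acid (chroman intact, cyclohexanone closed, acetic acid arm free) F3. Heating F3 in Ac2O/NaOAc at 130 °C forms the mixed anhydride, eliminates the β-aryloxy group and deprotonates the γ-position to an aryl dienyl ketene. This ketene closes by 6π-electrocyclisation to (4S)-4-[4-(acetyloxy)-8-methoxynaphthalen-1-yl]-8-methoxy-1-oxo-1,2,3,4-tetrahydronaphthalen-5-yl acetate F4. K2CO3 in MeOH removes both acetates to give 13.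

Step 5 is the third risk. The oxocarbenium ion may lose the C3 proton to a 3-aryl-4H-chromene instead of being alkylated, and base may open the chroman during saponification. The fallback sets out from 8 and comes back at 11, and it builds the acetic acid arm by allylation and oxidative degradation with no base. Hosomi–Sakurai allylation (allyltrimethylsilane, BF3·OEt2, CH2Cl2, −78 °C) gives 3-[(2R,3R,4S)-6-methoxy-3-(2-methoxyphenyl)-2-(prop-2-en-1-yl)-3,4-dihydro-2H-1-benzopyran-4-yl]propanoic acid F5. Ozonolysis (O3, CH2Cl2/MeOH, −78 °C, indicator end point; Me2S) gives 3-[(2R,3R,4S)-6-methoxy-3-(2-methoxyphenyl)-2-(2-oxoethyl)-3,4-dihydro-2H-1-benzopyran-4-yl]propanoic acid F6. Pinnick oxidation (NaClO2, NaH2PO4, 2-methyl-2-butene) gives diacid 11.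

**Further compounds**

F1 | step 4 | (2-methoxyphenyl)acetaldehyde | COc1ccccc1CC=O
F2 | step 4 | 3-[(3R,4S)-2-hydroxy-6-methoxy-3-(2-methoxyphenyl)-3,4-dihydro-2H-1-benzopyran-4-yl]propanoic acid (anomer mixture) | COc1ccc2c(c1)[C@@H](CCC(=O)O)[C@H](c1ccccc1OC)C(O)O2
F3 | step 6 | tetracyclic keto acid (chroman of 11 with the propanoic arm closed onto C5, acetic acid arm free) | COc1ccc2O[C@H](CC(=O)O)[C@@H](c4ccccc4OC)[C@@H]3CCC(=O)c1c23
F4 | step 6 | (4S)-4-[4-(acetyloxy)-8-methoxynaphthalen-1-yl]-8-methoxy-1-oxo-1,2,3,4-tetrahydronaphthalen-5-yl acetate | COc1cccc2c(OC(C)=O)ccc([C@@H]3CCC(=O)c4c(OC)ccc(OC(C)=O)c43)c12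
F5 | step 5 | 3-[(2R,3R,4S)-6-methoxy-3-(2-methoxyphenyl)-2-(prop-2-en-1-yl)-3,4-dihydro-2H-1-benzopyran-4-yl]propanoic acid | COc1ccc2c(c1)[C@@H](CCC(=O)O)[C@H](c1ccccc1OC)[C@@H](CC=C)O2
F6 | step 5 | 3-[(2R,3R,4S)-6-methoxy-3-(2-methoxyphenyl)-2-(2-oxoethyl)-3,4-dihydro-2H-1-benzopyran-4-yl]propanoic acid | COc1ccc2c(c1)[C@@H](CCC(=O)O)[C@H](c1ccccc1OC)[C@@H](CC=O)O2
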